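**Retrosynthetic overview**

1. The free phenols of the target (flavan locants; unprimed = upper, C4-linked unit; primed = lower unit) are released last by hydrogenolysis of a hexabenzyl ether.
2. The C3–OH/C4–H and C3'–OH/C4'–H pairs are taken back to two C=C bonds. Double hydroboration–oxidation of a bis(2H-chromene), anti to each C2 aryl group, sets C3, C4 and C3' from C2 and C2'.
3. Key disconnection: both pyran rings are opened at once by double RCM of an acyclic tetraene, ring C' of the lower unit at C3'=C4' and ring C of the upper unit at C3=C4. The enabling feature: in each unit C3–C4 lies between C4a (an arene carbon ortho to O1) and C2 (a benzylic carbon bound to O1). At the alkene oxidation level each ring is therefore the RCM product of an aryl 1-arylallyl ether and an ortho alkenyl group, and the interflavan C4–C6' bond is simply the aryl–C bond of a 1,1-diarylethylene.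
4. The tetraene comes from a 1,1-diarylethylene with one free and one silyl-masked phenol. Two successive iridium-catalysed asymmetric allylic etherifications, one per phenol and each with one molecule of the same cinnamyl carbonate, set C2' and then C2. The diarylethylene comes from an aryl bromide and an acetophenone tosylhydrazone by carbene cross-coupling.
5. Ring order: the four benzene rings (A, A', B, B') are bought; ring C' and then ring C are closed last, in the same operation.

Key step: step 12

Assumption: the (Sa,S,S) enantiomer of the phosphoramidite ligand is taken to give the S-configured branched aryl ethers needed here; if this substrate shows the opposite sense, the mirror-image ligand is used in steps 9 and 11 and nothing else changes.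

**Route**

Step 1
Reactants: 1 4-(benzyloxy)-2-hydroxybenzaldehyde
Product: 2 4-(benzyloxy)-5-bromo-2-hydroxybenzaldehyde
Conditions: NBS (1.05 equiv), MeCN, 0 °C to rt
Reagents that add atoms: N-bromosuccinimide, O=C1CCC(=O)N1Br
Why: Electrophilic aromatic bromination of the phenol should occur at C5, para to the free hydroxyl and ortho to the benzyloxy group, because the only other activated position (C3) is flanked by two oxygen substituents; this installs the handle for the future C4–C6' bond.

Step 2
Reactants: 2 4-(benzyloxy)-5-bromo-2-hydroxybenzaldehyde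
Product: 3 5-(benzyloxy)-4-bromo-2-ethenylphenol
Conditions: Ph3PCH3Br (2.5 equiv), KOtBu (2.5 equiv), THF, 0 °C to rt
Reagents that add atoms: methyltriphenylphosphonium bromide, C[P+](c1ccccc1)(c1ccccc1)c1ccccc1.[Br-]
Why: Wittig methylenation with excess ylide (one equivalent of base is held by the phenol) should turn the aldehyde into the vinyl group that supplies C4' of the lower unit, the aryl bromide and benzyl ether being inert to the ylide.

Step 3
Reactants: 4 1-[4-(benzyloxy)-2-hydroxyphenyl]ethan-1-one
Product: 5 1-{4-(benzyloxy)-2-[(triisopropylsilyl)oxy]phenyl}ethan-1-one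
Conditions: i-Pr3SiCl (1.3 equiv), imidazole (2.5 equiv), DMAP (10 mol%), DMF, 40 °C
Reagents that add atoms: chlorotri(propan-2-yl)silane, CC(C)[Si](Cl)(C(C)C)C(C)C
Why: Imidazole-mediated O-silylation of the hydrogen-bonded ortho-hydroxy ketone should give the aryl triisopropylsilyl ether, a mask that resists hindered lithium alkoxide at 100 °C, comes off with fluoride without acid, and keeps the two phenolic oxygens of the later diarylethylene distinguishable.

Step 4
Reactants: 5 1-{4-(benzyloxy)-2-[(triisopropylsilyl)oxy]phenyl}ethan-1-one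
Product: 6 N-tosylhydrazone of 5
Conditions: TsNHNH2 (1.1 equiv), MeOH, 60 °C
Reagents that add atoms: 4-methylbenzenesulfonohydrazide, Cc1ccc(cc1)S(=O)(=O)NN
Why: Condensation of the methyl ketone with tosylhydrazide should give the E N-tosylhydrazone, the carbene precursor for the next step, the aryl silyl ether being stable to the weakly acidic medium.

Step 5
Reactants: 3 5-(benzyloxy)-4-bromo-2-ethenylphenol; 6 N-tosylhydrazone of 5
Product: 8 5-(benzyloxy)-4-(1-{4-(benzyloxy)-2-[(triisopropylsilyl)oxy]phenyl}ethenyl)-2-ethenylphenol, via diazoalkane 7 (not isolated)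
Conditions: Pd2(dba)3 (2.5 mol%), XPhos (10 mol%), LiOtBu (4 equiv), 1,4-dioxane, 100 °C; aqueous NH4Cl work-up
Reagents that add atoms: none
Why: Barluenga–Valdés coupling: LiOtBu converts 6 by Bamford–Stevens fragmentation into diazoalkane 7, the arylpalladium bromide formed from 3 and zerovalent palladium traps it as a palladium carbene, and aryl migration followed by β-hydride elimination from the methyl group should give the 1,1-diarylethylene whose aryl–C bond is the future interflavan C4–C6' bond, with one phenol free and the other still silylated.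

Step 6
Reactants: 9 3,4-bis(benzyloxy)benzaldehyde
Product: 10 ethyl (2E)-3-[3,4-bis(benzyloxy)phenyl]prop-2-enoate
Conditions: (EtO)2P(O)CH2CO2Et (1.2 equiv), NaH (1.2 equiv), THF, 0 °C to rt
Reagents that add atoms: triethyl phosphonoacetate, CCOC(=O)CP(=O)(OCC)OCC
Why: Horner–Wadsworth–Emmons olefination of an aromatic aldehyde with a stabilised phosphonate anion should give the E cinnamate.

Step 7
Reactants: 10 ethyl (2E)-3-[3,4-bis(benzyloxy)phenyl]prop-2-enoate
Product: 11 (2E)-3-[3,4-bis(benzyloxy)phenyl]prop-2-en-1-ol
Conditions: i-Bu2AlH (2.2 equiv), CH2Cl2, −78 °C; aqueous potassium sodium tartrate work-up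
Reagents that add atoms: none
Why: 1,2-Reduction of the unsaturated ester with i-Bu2AlH at low temperature should give the E allylic alcohol without touching the alkene or the benzyl ethers.

Step 8
Reactants: 11 (2E)-3-[3,4-bis(benzyloxy)phenyl]prop-2-en-1-ol
Product: 12 (2E)-3-[3,4-bis(benzyloxy)phenyl]prop-2-en-1-yl methyl carbonate
Conditions: ClCO2Me (1.3 equiv), pyridine (2 equiv), CH2Cl2, 0 °C
Reagents that add atoms: methyl chloroformate, COC(=O)Cl
Why: Acylation of the primary allylic alcohol with a chloroformate should give the linear allylic carbonate, the standard electrophile for iridium-catalysed allylic substitution, prepared in quantity for use in steps 9 and 11.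

Step 9
Reactants: 8 5-(benzyloxy)-4-(1-{4-(benzyloxy)-2-[(triisopropylsilyl)oxy]phenyl}ethenyl)-2-ethenylphenol; 12 (2E)-3-[3,4-bis(benzyloxy)phenyl]prop-2-en-1-yl methyl carbonate
Product: 14 lower-ring (1S)-allylic ether of 8, via lithium aryloxide 13 (not isolated)
Conditions: LiN(SiMe3)2 (1.0 equiv), THF, 0 °C; then 12 (1.2 equiv), [Ir(cod)Cl]2 (2 mol%), (Sa,S,S)-(1,1'-binaphthalene-2,2'-diyl) N,N-bis(1-phenylethyl)phosphoramidite (4 mol%, catalyst pre-activated with n-PrNH2, volatiles removed), THF, 50 °C
Reagents that add atoms: none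
Why: Iridium-catalysed asymmetric allylic etherification: the lithium aryloxide should attack the aryl-bearing terminus of the π-allyl iridium complex formed from 12 to give the branched aryl 1-arylallyl ether, the chiral phosphoramidite setting the new stereocenter (future C2') as S under catalyst control, while the silyl-masked phenol cannot react so that exactly one allyl unit is taken up; the non-nucleophilic amide base avoids addition to the 1,1-diarylethylene.

Step 10
Reactants: 14 lower-ring (1S)-allylic ether of 8
Product: 15 5-(benzyloxy)-2-[1-(2-(benzyloxy)-4-{[(1S)-1-[3,4-bis(benzyloxy)phenyl]prop-2-en-1-yl]oxy}-5-ethenylphenyl)ethenyl]phenol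
Conditions: Bu4NF (1.1 equiv), AcOH (1.1 equiv), THF, 0 °C to rt
Reagents that add atoms: none
Why: Fluoride-induced cleavage of the aryl triisopropylsilyl ether, driven by Si–F bond formation and buffered with acetic acid, should free the upper-ring phenol without touching the benzyl ethers, the alkenes or the acid- and base-sensitive allylic ether, whose stereocenter is not involved.

Step 11
Reactants: 15 5-(benzyloxy)-2-[1-(2-(benzyloxy)-4-{[(1S)-1-[3,4-bis(benzyloxy)phenyl]prop-2-en-1-yl]oxy}-5-ethenylphenyl)ethenyl]phenol; 12 (2E)-3-[3,4-bis(benzyloxy)phenyl]prop-2-en-1-yl methyl carbonate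
Product: 17 tetraene bis[(1S)-allylic ether], via lithium aryloxide 16 (not isolated)
Conditions: LiN(SiMe3)2 (1.0 equiv), THF, 0 °C; then 12 (1.3 equiv), [Ir(cod)Cl]2 (3 mol%), (Sa,S,S)-(1,1'-binaphthalene-2,2'-diyl) N,N-bis(1-phenylethyl)phosphoramidite (6 mol%, catalyst pre-activated with n-PrNH2, volatiles removed), THF, 50 °C
Reagents that add atoms: none
Why: A second iridium-catalysed asymmetric allylic etherification, now at the aryloxide ortho to the 1-arylethenyl group, should give the second branched ether with the new stereocenter (future C2) set as S by the same ligand; because the two centres are set in independent catalyst-controlled events, most of the minor enantiomer of either event ends in separable S,R and R,S diastereomers, which raises the enantiopurity of the S,S tetraene.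

Step 12
Reactants: 17 tetraene bis[(1S)-allylic ether]
Product: 19 bis(2H-chromene), via lower-ring-closed triene 18 (not isolated)
Conditions: second-generation Hoveyda–Grubbs catalyst RuCl2(H2IMes)(=CH-C6H4-2-O-i-Pr) (two portions of 5 mol%), 1,4-benzoquinone (10 mol%), toluene (0.005 M), 70 °C, argon sparge, exclusion of light
Reagents that add atoms: none
Why: Ruthenium-alkylidene olefin metathesis by the metallacyclobutane mechanism: the catalyst loads onto a monosubstituted vinyl group, adds across the alkenyl group ortho to the same ether oxygen and cycloreverts with loss of ethylene, once for each pyran ring. The closest known reaction type is RCM of 2-alkenylphenyl allyl ethers to 2H-chromenes with second-generation ruthenium catalysts, including closure onto α-aryl styrenes (1,1-diarylethylenes) to give 4-aryl-2H-chromenes. Ring C' of the lower unit should close first as a six-membered ring by joining the styrene CH and the allylic CH into the cis C3'=C4' bond (triene 18); ring C of the upper unit then closes as a six-membered ring onto the 1,1-diarylethylene, giving the trisubstituted C3=C4 bond that carries the lower unit on C4. No stereocenter is created: the two S centres from steps 9 and 11 (future C2' and C2) lie outside the reacting π systems and are carried through to direct the hydroboration of step 13. The step needs pairing selectivity and freedom from double-bond migration: each allylic vinyl group can reach only the alkenyl group ortho to its own oxygen in a six-membered closure (a crossed pairing would need a ten-membered or para-bridged ring), high dilution disfavours cross-metathesis, and benzoquinone intercepts ruthenium hydrides that would isomerise the allyl ethers or the products.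

Step 13
Reactants: 19 bis(2H-chromene)
Product: 21 hexa-O-benzyl ether of the target, via bis(alkylborane) 20 (not isolated)
Conditions: BH3·SMe2 (4 equiv), THF, 0 °C to rt; then 3 M NaOH, 30% H2O2, 0 °C to rt
Reagents that add atoms: borane–dimethyl sulfide, C[S+](C)[BH3-] (boron held in 20, hydrogen kept in 21); hydrogen peroxide, OO
Why: Hydroboration–oxidation of 2H-chromenes (flav-3-enes): boron should add to C3 and C3' (remote from the electron-rich benzylic carbon and next to the O-bearing C2) in a syn four-centre addition on the face opposite the C2 aryl group, which sets C3 and C3' trans to the C2 aryl groups and, at the trisubstituted upper alkene, delivers hydrogen to C4 cis to boron so that the C4 aryl group ends trans to the C3 oxygen (the 4α linkage), the C–B bonds then being oxidised with retention.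

Step 14
Reactants: 21 hexa-O-benzyl ether of the target
Product: 22 target
Conditions: H2 (1 atm), Pd(OH)2/C (20 wt%), THF/MeOH 1:1, rt; filtration, Sephadex LH-20 (MeOH)
Reagents that add atoms: none
Why: Catalytic hydrogenolysis of the six aryl benzyl ethers under neutral conditions should release the free phenols without acid-promoted cleavage of the interflavan bond or epimerisation, no stereocenter being touched.

**Compound list**

1 | 4-(benzyloxy)-2-hydroxybenzaldehyde | O=Cc1ccc(OCc2ccccc2)cc1O | starting material
2 | 4-(benzyloxy)-5-bromo-2-hydroxybenzaldehyde | O=Cc1cc(Br)c(OCc2ccccc2)cc1O | intermediate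
3 | 5-(benzyloxy)-4-bromo-2-ethenylphenol | C=Cc1cc(Br)c(OCc2ccccc2)cc1O | intermediate
4 | 1-[4-(benzyloxy)-2-hydroxyphenyl]ethan-1-one | CC(=O)c1ccc(OCc2ccccc2)cc1O | starting material
5 | 1-{4-(benzyloxy)-2-[(triisopropylsilyl)oxy]phenyl}ethan-1-one | CC(=O)c1ccc(OCc2ccccc2)cc1O[Si](C(C)C)(C(C)C)C(C)C | intermediate
6 | (E)-N'-(1-{4-(benzyloxy)-2-[(triisopropylsilyl)oxy]phenyl}ethylidene)-4-methylbenzenesulfonohydrazide | C/C(=N\NS(=O)(=O)c1ccc(C)cc1)c1ccc(OCc2ccccc2)cc1O[Si](C(C)C)(C(C)C)C(C)C | intermediate
7 | [5-(benzyloxy)-2-(1-diazoethyl)phenoxy]tri(propan-2-yl)silane | CC(=[N+]=[N-])c1ccc(OCc2ccccc2)cc1O[Si](C(C)C)(C(C)C)C(C)C | intermediate (not isolated)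
8 | 5-(benzyloxy)-4-(1-{4-(benzyloxy)-2-[(triisopropylsilyl)oxy]phenyl}ethenyl)-2-ethenylphenol | C=Cc1cc(C(=C)c2ccc(OCc3ccccc3)cc2O[Si](C(C)C)(C(C)C)C(C)C)c(OCc2ccccc2)cc1O | intermediate
9 | 3,4-bis(benzyloxy)benzaldehyde | O=Cc1ccc(OCc2ccccc2)c(OCc2ccccc2)c1 | starting material
10 | ethyl (2E)-3-[3,4-bis(benzyloxy)phenyl]prop-2-enoate | CCOC(=O)/C=C/c1ccc(OCc2ccccc2)c(OCc2ccccc2)c1 | intermediate
11 | (2E)-3-[3,4-bis(benzyloxy)phenyl]prop-2-en-1-ol | OC/C=C/c1ccc(OCc2ccccc2)c(OCc2ccccc2)c1 | intermediate
12 | (2E)-3-[3,4-bis(benzyloxy)phenyl]prop-2-en-1-yl methyl carbonate | COC(=O)OC/C=C/c1ccc(OCc2ccccc2)c(OCc2ccccc2)c1 | intermediate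
13 | lithium aryloxide of 8 | [Li+].C=Cc1cc(C(=C)c2ccc(OCc3ccccc3)cc2O[Si](C(C)C)(C(C)C)C(C)C)c(OCc2ccccc2)cc1[O-] | intermediate (not isolated)
14 | {5-(benzyloxy)-2-[1-(2-(benzyloxy)-4-{[(1S)-1-[3,4-bis(benzyloxy)phenyl]prop-2-en-1-yl]oxy}-5-ethenylphenyl)ethenyl]phenoxy}tri(propan-2-yl)silane (8 with its free phenolic oxygen carrying the S-configured 1-arylallyl group) | CC(C)[Si](C(C)C)(C(C)C)Oc1cc(OCc2ccccc2)ccc1C(=C)c1cc(C=C)c(O[C@@H](C=C)c2ccc(OCc3ccccc3)c(OCc3ccccc3)c2)cc1OCc1ccccc1 | intermediate
15 | 5-(benzyloxy)-2-[1-(2-(benzyloxy)-4-{[(1S)-1-[3,4-bis(benzyloxy)phenyl]prop-2-en-1-yl]oxy}-5-ethenylphenyl)ethenyl]phenol | Oc1cc(OCc2ccccc2)ccc1C(=C)c1cc(C=C)c(O[C@@H](C=C)c2ccc(OCc3ccccc3)c(OCc3ccccc3)c2)cc1OCc1ccccc1 | intermediate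
16 | lithium aryloxide of 15 | [Li+].[O-]c1cc(OCc2ccccc2)ccc1C(=C)c1cc(C=C)c(O[C@@H](C=C)c2ccc(OCc3ccccc3)c(OCc3ccccc3)c2)cc1OCc1ccccc1 | intermediate (not isolated)
17 | tetraene: the 1,1-diarylethylene in which each of the two phenolic oxygens carries a (1S)-1-[3,4-bis(benzyloxy)phenyl]prop-2-en-1-yl group (both centres S) | C=C[C@H](Oc1cc(OCc2ccccc2)ccc1C(=C)c1cc(C=C)c(O[C@@H](C=C)c2ccc(OCc3ccccc3)c(OCc3ccccc3)c2)cc1OCc1ccccc1)c1ccc(OCc2ccccc2)c(OCc2ccccc2)c1 | intermediate
18 | triene with the lower ring closed: (2S)-7-(benzyloxy)-2-[3,4-bis(benzyloxy)phenyl]-2H-chromene carrying at C6 the 1-arylethenyl group whose aryl ring still bears the (1S)-allylic ether | C=C[C@H](Oc1cc(OCc2ccccc2)ccc1C(=C)c1cc2c(cc1OCc1ccccc1)O[C@H](c1ccc(OCc3ccccc3)c(OCc3ccccc3)c1)C=C2)c1ccc(OCc2ccccc2)c(OCc2ccccc2)c1 | intermediate (not isolated)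
19 | (2S)-7-(benzyloxy)-2-[3,4-bis(benzyloxy)phenyl]-4-{(2S)-7-(benzyloxy)-2-[3,4-bis(benzyloxy)phenyl]-2H-chromen-6-yl}-2H-chromene | c1ccccc1COc1ccc2c(c1)O[C@H](c1ccc(OCc3ccccc3)c(OCc3ccccc3)c1)C=C2c1cc2c(cc1OCc1ccccc1)O[C@H](c1ccc(OCc3ccccc3)c(OCc3ccccc3)c1)C=C2 | intermediate
20 | bis(alkylborane): 21 with a BH2 group in place of each of the C3 and C3' hydroxyls, same spatial arrangement | c1ccccc1COc1ccc2c(c1)O[C@H](c1ccc(OCc3ccccc3)c(OCc3ccccc3)c1)[C@@H](B)[C@@H]2c1cc2c(cc1OCc1ccccc1)O[C@H](c1ccc(OCc3ccccc3)c(OCc3ccccc3)c1)[C@@H](B)C2 | intermediate (not isolated)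
21 | hexa-O-benzyl ether of the target, 7,3',4'-tri-O-benzyl in each unit (upper unit 2,3-trans-3,4-trans, lower unit 2,3-trans; all five centres arranged as in the target) | c1ccccc1COc1ccc2c(c1)O[C@H](c1ccc(OCc3ccccc3)c(OCc3ccccc3)c1)[C@@H](O)[C@@H]2c1cc2c(cc1OCc1ccccc1)O[C@H](c1ccc(OCc3ccccc3)c(OCc3ccccc3)c1)[C@@H](O)C2 | intermediate
22 | (2R,3S,4R)-2-(3,4-dihydroxyphenyl)-4-[(2R,3S)-2-(3,4-dihydroxyphenyl)-3,7-dihydroxy-3,4-dihydro-2H-chromen-6-yl]-3,4-dihydro-2H-chromene-3,7-diol | Oc1ccc2c(c1)O[C@H](c1ccc(O)c(O)c1)[C@@H](O)[C@@H]2c1cc2c(cc1O)O[C@H](c1ccc(O)c(O)c1)[C@@H](O)C2 | target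

**Step count and risks**

Total step count: 14. Longest linear sequence: 9 steps (steps 3, 4, 5, 9, 10, 11, 12, 13, 14; the branches through steps 1, 2 and through steps 6, 7, 8 are equally long).

Steps most likely to fail:

Step 12. The second ring closure may stall: the 1,1-diarylethylene is ortho-substituted on both rings and may not engage the ruthenium alkylidene after the lower ring has closed, while ruthenium hydride-mediated double-bond migration or light-induced ring opening of the chromenes competes at the temperature needed. The fallback gives up the dimer-level double closure in favour of monomer-level closure followed by the classical acid-mediated interflavan coupling. It sets out from 1 and 12 and comes back at 21. Wittig methylenation of 1 (as in step 2) gives 5-(benzyloxy)-2-ethenylphenol F1. Iridium-catalysed etherification of its lithium aryloxide with 12 (as in step 9) then gives 4-(benzyloxy)-2-{[(1S)-1-[3,4-bis(benzyloxy)phenyl]prop-2-en-1-yl]oxy}-1-ethenylbenzene F2. RCM of this unhindered styrene and allyl ether pair (same ruthenium catalyst, CH2Cl2, 40 °C) still closes the pyran ring through C3=C4 and gives (2S)-7-(benzyloxy)-2-[3,4-bis(benzyloxy)phenyl]-2H-chromene F3. One portion of F3 is hydroborated and oxidised as in step 13 to tri-O-benzylfisetinidol F4, the nucleophile. The other portion is dihydroxylated (OsO4 cat., NMO, acetone/water) anti to the C2 aryl group to give the 2,3-trans-3,4-cis diol, tri-O-benzylleucofisetinidin F5, the electrophile. BF3·OEt2 (CH2Cl2, −78 to −30 °C) ionises the C4 hydroxyl of F5 to the para-benzyloxy-stabilised benzylic cation in the presence of excess F4. Attack by C6 of F4 anti to the C3 hydroxyl should give 21, to be separated from C8-linked and 4β isomers.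

Step 5. Oxidative addition may be slow because the aryl bromide carries a para aryloxide under the basic conditions. The diazoalkane, hindered by its ortho silyloxy group, may collapse by 1,2-hydrogen shift before palladium intercepts it. The silyl ether may be lost to the alkoxide base at 100 °C, and Heck-type consumption of the vinyl group may compete. The fallback builds the diarylethylene by carbonyl addition and dehydration instead of carbene coupling. It sets out from 3 and 5 and comes back at 8. Compound 3 is deprotonated (MeLi, 1.0 equiv, THF, −78 °C) and the resulting lithium aryloxide undergoes bromine–lithium exchange (t-BuLi, 2.0 equiv, −78 °C, faster than addition to the styrene). Transmetalation with CeCl3 and addition to ketone 5 give, after aqueous NH4Cl work-up, the racemic tertiary carbinol 5-(benzyloxy)-4-(1-{4-(benzyloxy)-2-[(triisopropylsilyl)oxy]phenyl}-1-hydroxyethyl)-2-ethenylphenol F6. This para-hydroxybenzylic alcohol should lose water under mild acid catalysis (pyridinium p-toluenesulfonate, toluene, 50 °C), which the aryl silyl ether tolerates, and so return 8.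

Step 13. Three processes may intervene: boron may be placed at the benzylic C4' of the lower, 1,2-disubstituted chromene; the β-aryloxy organoborane may undergo β-elimination with opening of the pyran ring; and hydroboration of the hindered trisubstituted upper alkene may be incomplete. The fallback replaces uncatalysed borane addition by copper-catalysed borylcupration–protonation, which gives an isolable boronic ester. It sets out from 19 and comes back at 21. B2pin2 (2.5 equiv), (IPr)CuCl (10 mol%, IPr = 1,3-bis(2,6-diisopropylphenyl)imidazol-2-ylidene), NaOtBu (20 mol%) and MeOH (4 equiv) in THF at rt should add boron to C3 and C3' and copper to the benzylic C4 and C4', syn and anti to the C2 aryl groups. Protonation of the C–Cu bonds with retention gives the bis(pinacol boronate) F7, whose boronic ester groups resist β-elimination. Oxidation with NaBO3·4H2O (THF/water, rt) proceeds with retention and returns 21.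

**Further compounds**

F1 | step 12 | 5-(benzyloxy)-2-ethenylphenol | C=Cc1ccc(OCc2ccccc2)cc1O
F2 | step 12 | 4-(benzyloxy)-2-{[(1S)-1-[3,4-bis(benzyloxy)phenyl]prop-2-en-1-yl]oxy}-1-ethenylbenzene | C=C[C@H](Oc1cc(OCc2ccccc2)ccc1C=C)c1ccc(OCc2ccccc2)c(OCc2ccccc2)c1
F3 | step 12 | (2S)-7-(benzyloxy)-2-[3,4-bis(benzyloxy)phenyl]-2H-chromene | c1ccccc1COc1ccc2c(c1)O[C@H](c1ccc(OCc3ccccc3)c(OCc3ccccc3)c1)C=C2
F4 | step 12 | (2R,3S)-7-(benzyloxy)-2-[3,4-bis(benzyloxy)phenyl]-3,4-dihydro-2H-chromen-3-ol (tri-O-benzylfisetinidol) | c1ccccc1COc1ccc2c(c1)O[C@H](c1ccc(OCc3ccccc3)c(OCc3ccccc3)c1)[C@@H](O)C2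
F5 | step 12 | (2R,3S,4S)-7-(benzyloxy)-2-[3,4-bis(benzyloxy)phenyl]-3,4-dihydro-2H-chromene-3,4-diol (2,3-trans-3,4-cis) | c1ccccc1COc1ccc2c(c1)O[C@H](c1ccc(OCc3ccccc3)c(OCc3ccccc3)c1)[C@@H](O)[C@H]2O
F6 | step 5 | racemic 5-(benzyloxy)-4-(1-{4-(benzyloxy)-2-[(triisopropylsilyl)oxy]phenyl}-1-hydroxyethyl)-2-ethenylphenol | CC(O)(c1ccc(OCc2ccccc2)cc1O[Si](C(C)C)(C(C)C)C(C)C)c1cc(C=C)c(O)cc1OCc1ccccc1
F7 | step 13 | bis(pinacol boronate): 21 with a 4,4,5,5-tetramethyl-1,3,2-dioxaborolan-2-yl group in place of each of the C3 and C3' hydroxyls, same spatial arrangement | c1ccccc1COc1ccc2c(c1)O[C@H](c1ccc(OCc3ccccc3)c(OCc3ccccc3)c1)[C@@H](B3OC(C)(C)C(C)(C)O3)[C@@H]2c1cc2c(cc1OCc1ccccc1)O[C@H](c1ccc(OCc3ccccc3)c(OCc3ccccc3)c1)[C@@H](B1OC(C)(C)C(C)(C)O1)C2
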